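The runs are simulated for substances that don't exist; the scatter is artificial.

I began with the pool.

- green: Z 1.6 M; J 0.080 M; run made earlier
- flask: Z 0.80 M; J 0.0800 M; time 15 d

green run (percent of the Z and J together charged)

| time / d | Q / % | D / % | Z / % |
|---|---|---|---|
| 0.333 | 0 | 3.5 | 97.3 |
| 0.833 | 0 | 6.6 | 92.9 |
| 2.08 | 0 | 15.3 | 83.0 |
| 5.00 | 1.3 | 29.7 | 64.4 |

(scatter of a reading: 0.5 percentage points)

1. ratio of Q to D at 6.0 h
2. ratio of Q to D at 15 d
3. which of Q and D there is more of at 15 d



In the green run Z fell as a plain exponential decay. From its first and last readings I read 7.84 d as the time in which Z and J, counted together as one fraction of the charge, fall to half: the pool half-life. Run back to zero time, that curve starts at 100% of the charge, yet Z alone was 95.2% of the green charge. So I treated J as a small correction that joins Z.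

Then I turned the settings by hand. Lowering Z from 1.6 M to 0.80 M should change nothing in a first-order decay, though no run had tested that. Raising the share of J to 9.09% should, by my hand reckoning, add to the pool. The time, 15 d, is 1.91 pool half-lives, which left Z at 26.5% of the charge. Q lagged, so I scaled the green ratio of Q to D at 5.00 d in proportion to time and got 0.131, with D ahead. At 6.0 h I offered no figure, because Q still read zero.

The forecast, higher than mine, gave 2.000 × 10⁻⁴ at 6.0 h and 0.4 at 15 d, with D ahead, holding that “Q comes after D rather than directly from Z”.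

The flask gave 0.0118 at 6.0 h and 0.0867 at 15 d, with D ahead, 52.5% against 4.55%.

    D ⇌ Q (K = 0.760, k = 6.10 × 10⁻⁶ min⁻¹)
    D ⇌ E (K = 0.360, k = 8.11 × 10⁻⁵ min⁻¹)
    J → Q (k = 2.83 × 10⁻⁴ min⁻¹)
    Z ⇌ J (K = 0.00103, k = 2.04 × 10⁻⁴ min⁻¹)
    Z → D (k = 6.20 × 10⁻⁵ min⁻¹)

The pool half-life had put Z in this flask at 26.5%, and the flask held 26.0%. Part of what keeps the pool together is the backward run from J to Z: without it, the ratio of Q to D in this flask goes from 0.0867 to 3.36 at 15 d, and Q leads. At 6.0 h, taking that run away moves the ratio in this flask from 0.0118 to 0.629. In the neighbour flask with 0.32 M of J, where Z was 71.4% of the charge, the same half-life applied, and Z stood at 26.0% of the charge.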